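**Retrosynthetic overview**
- The target is epiafzelechin-(4β→8)-ent-epiafzelechin-(4α→8)-epiafzelechin. The two natural (2R,3R) units come from the chiral pool; only the unnatural (2S,3S,4R) middle unit is built.
- Last C–C disconnection: C4(top)–C8(middle), a Lewis-acid 4→8 coupling of a C4-activated epiafzelechin with the middle–bottom dimer, followed by global hydrogenolysis.
- Key disconnection: ring C of the middle unit, O1–C2 and C3–C4 in one [4+2] event. The partners are an o-quinone methide (O1=C8a–C4a=C4, with C4 already carrying C8 of the bottom unit) and a (Z)-2-arylvinylboronate (C2=C3) whose boron is a masked 3-OH.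
- Enabling feature: ring A of the middle unit is a phloroglucinol ring with O1 ortho to C4a, so O1–C8a–C4a–C4 is a latent oxadiene with a doubly benzylic C4, and C2=C3 is a p-oxygenated styrene. The cis C2/C3 pair is carried in by the Z-alkene and C4 follows by steric control.
- Ring order: all rings of the top and bottom units and ring A of the middle unit are bought; ring B of the middle unit comes with the alkyne; ring C of the middle unit is the only ring formed (step 7).

Key step: step 7

Assumption: (−)-epiafzelechin is taken as a purchasable chiral-pool compound; which antipode of the chiral acid in step 7 is matched to the enantiopure quinone methide cannot be deduced with certainty, and the acid enantiomer is chosen to deliver 13.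

**Step 1**
Reactants: 1 (−)-epiafzelechin
Product: 2 (2R,3R)-5,7-bis(benzyloxy)-2-[4-(benzyloxy)phenyl]chroman-3-ol
Conditions: BnBr (3.3 equiv), K2CO3, DMF, 0 °C to rt
Reagents that add atoms: benzyl bromide, BrCc1ccccc1
Why: Williamson etherification alkylates the three phenoxides formed by K2CO3 while the un-ionised secondary 3-OH is left, and neither stereocenter is touched.

**Step 2**
Reactants: 2 (2R,3R)-5,7-bis(benzyloxy)-2-[4-(benzyloxy)phenyl]chroman-3-ol
Product: 3 (2R,3R)-3,5,7-tris(benzyloxy)-2-[4-(benzyloxy)phenyl]chromane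
Conditions: NaH, BnBr, DMF, 0 °C to rt
Reagents that add atoms: benzyl bromide, BrCc1ccccc1
Why: Williamson etherification of the sodium alkoxide puts a hydrogenolysable benzyl group on O3 so that the unit tolerates organolithium chemistry; C2 and C3 are untouched.

**Step 3**
Reactants: 3 (2R,3R)-3,5,7-tris(benzyloxy)-2-[4-(benzyloxy)phenyl]chromane
Product: 4 (2R,3R)-8-bromo-3,5,7-tris(benzyloxy)-2-[4-(benzyloxy)phenyl]chromane
Conditions: NBS (1.0 equiv), CH2Cl2, −78 °C to 0 °C
Reagents that add atoms: N-bromosuccinimide, BrN1C(=O)CCC1=O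
Why: Electrophilic aromatic bromination should occur at C8 of ring A, the most nucleophilic and least hindered position of 5,7-dibenzyloxyflavans, and not on the mono-oxygenated ring B.

**Step 4**
Reactants: 5 2,4,6-trihydroxybenzaldehyde
Product: 6 2,4-bis(benzyloxy)-6-hydroxybenzaldehyde
Conditions: BnBr (2.05 equiv), K2CO3, DMF, rt
Reagents that add atoms: benzyl bromide, BrCc1ccccc1
Why: Williamson etherification should stop at the dibenzyl stage because the last hydroxyl is held in a strong hydrogen bond to the ortho formyl group and is the least nucleophilic.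

**Step 5**
Reactants: 4 (2R,3R)-8-bromo-3,5,7-tris(benzyloxy)-2-[4-(benzyloxy)phenyl]chromane; 6 2,4-bis(benzyloxy)-6-hydroxybenzaldehyde
Product: 9 [4,6-bis(benzyloxy)-2-hydroxyphenyl]{(2R,3R)-3,5,7-tris(benzyloxy)-2-[4-(benzyloxy)phenyl]chroman-8-yl}methanol (both carbinol epimers), via 8-lithio-3,5,7,4'-tetra-O-benzylepiafzelechin 7 (not isolated), via sodium 3,5-bis(benzyloxy)-2-formylphenolate 8 (not isolated)
Conditions: 4, n-BuLi (1.05 equiv), THF, −78 °C; 6 pre-treated with NaH (1.0 equiv), THF, 0 °C, then added by cannula, −78 to −30 °C; pH 7 phosphate buffer quench; crude 9 used at once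
Reagents that add atoms: none
Why: Bromine–lithium exchange gives the C8 aryllithium, which adds 1,2 to the formyl group of the salicylaldehyde masked as its phenoxide; the new carbinol center forms unselectively and is erased in step 7.

**Step 6**
Reactants: 10 1-(benzyloxy)-4-ethynylbenzene
Product: 11 (Z)-2-{2-[4-(benzyloxy)phenyl]ethenyl}-4,4,5,5-tetramethyl-1,3,2-dioxaborolane
Conditions: pinacolborane, [RhCl(cod)]2 (1.5 mol%), P(i-Pr)3 (6 mol%), Et3N, cyclohexane, rt
Reagents that add atoms: pinacolborane, CC1(C)OBOC1(C)C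
Why: Rhodium-catalysed trans-hydroboration of a terminal alkyne proceeds through a rhodium vinylidene, so boron adds anti-Markovnikov and anti, giving the Z-alkenylboronate.

**Step 7**
Reactants: 9 [4,6-bis(benzyloxy)-2-hydroxyphenyl]{(2R,3R)-3,5,7-tris(benzyloxy)-2-[4-(benzyloxy)phenyl]chroman-8-yl}methanol; 11 (Z)-2-{2-[4-(benzyloxy)phenyl]ethenyl}-4,4,5,5-tetramethyl-1,3,2-dioxaborolane
Product: 13 hepta-O-benzyl 3-deoxy-3-(pinacolboryl)-ent-epiafzelechin-(4α→8)-epiafzelechin (upper unit 2,3-cis-3,4-trans with the boronate in place of the 3-OH; lower unit (2R,3R) with 3-OBn), via o-quinone methide 12 (not isolated)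
Conditions: 3,3'-bis(2,4,6-triisopropylphenyl)-1,1'-binaphthalene-2,2'-diyl N-triflylphosphoramide (10 mol%, from the enantiomeric series that gives 13), 11 (2.5 equiv), 4 Å molecular sieves, toluene, 0 °C to rt
Reagents that add atoms: none
Why: Proposed new method: the chiral Brønsted acid dehydrates 9 to the o-quinone methide 12 (O1=C8a–C4a=C4 of the future middle unit), held in a chiral hydrogen-bonded ion pair, and 12 is intercepted in an inverse-demand oxa-[4+2] cycloaddition by 11, whose boron-bearing carbon (future C3) leads the bond formation to C4 while O1 closes on the p-benzyloxybenzylic carbon (future C2); the closest known reactions are the Brønsted-acid-catalysed enantioselective [4+2] cycloadditions of o-hydroxybenzhydrol-derived o-quinone methides with 1,2-disubstituted styrenes of the anethole type and the use of alkenylboronates as 2π partners in inverse-demand cycloadditions, the new element being a β-borylstyrene as the 2π partner. Ring C of the middle unit is closed by an intermolecular, concerted but asynchronous hetero-Diels–Alder reaction (in the stepwise limit, C3–C4 first and then 6-exo-trig capture of the benzylic cation by O1). C2 and C3 are set cis because the addition is suprafacial on the Z-alkene, boron standing in for the 3-oxygen. C4 is set trans to C3 because, for either geometry of 12, the transition state that keeps the pinacolboronate out of the cleft between ring A with its peri 5-benzyloxy group and the bottom-unit aryl on C4 leads to the 3,4-trans adduct; the absolute sense (ent-epi, 4α series) is chosen by the catalyst, and since the bottom unit is already enantiopure the wrong-face adduct is a diastereomer that chromatography should remove. The step needs regioselectivity (C3 and not C2 bonding to C4), secured because only attack through the boron-bearing carbon develops a p-alkoxybenzylic cation and boron, unlike an enol oxygen, is no π-donor, and chemoselectivity over Friedel–Crafts self-condensation, secured by the excess of 11 and the low standing concentration of 12.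

**Step 8**
Reactants: 13 hepta-O-benzyl 3-deoxy-3-(pinacolboryl)-ent-epiafzelechin-(4α→8)-epiafzelechin
Product: 14 5,7,4'-tri-O-benzyl-ent-epiafzelechin-(4α→8)-3,5,7,4'-tetra-O-benzylepiafzelechin (upper unit (2S,3S,4S) with free 3-OH; lower unit (2R,3R))
Conditions: 30% H2O2, 2 M NaOH, THF, 0 °C to rt
Reagents that add atoms: hydrogen peroxide, OO
Why: Boronate oxidation: hydroperoxide adds to boron and the C3–B bond migrates to oxygen with retention, so the 3-OH inherits the 2,3-cis-3,4-trans arrangement set in step 7, while benzyl ethers and arenes are inert.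

**Step 9**
Reactants: 2 (2R,3R)-5,7-bis(benzyloxy)-2-[4-(benzyloxy)phenyl]chroman-3-ol
Product: 15 (2R,3R,4S)-5,7-bis(benzyloxy)-2-[4-(benzyloxy)phenyl]-4-(2-ethoxyethoxy)chroman-3-ol
Conditions: DDQ (2 equiv), 2-ethoxyethanol (5 equiv), CH2Cl2, rt
Reagents that add atoms: 2-ethoxyethanol, CCOCCO
Why: DDQ abstracts hydride from the benzylic C4–H activated by the 5,7-dioxygenated ring A, and the alcohol should capture the resulting cation anti to the 3-OH, giving the 4β ether (3,4-trans).

**Step 10**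
Reactants: 14 5,7,4'-tri-O-benzyl-ent-epiafzelechin-(4α→8)-3,5,7,4'-tetra-O-benzylepiafzelechin; 15 (2R,3R,4S)-5,7-bis(benzyloxy)-2-[4-(benzyloxy)phenyl]-4-(2-ethoxyethoxy)chroman-3-ol
Product: 16 deca-O-benzyl epiafzelechin-(4β→8)-ent-epiafzelechin-(4α→8)-epiafzelechin (top (2R,3R,4R), middle (2S,3S,4R), bottom (2R,3R); 3-OH free on top and middle, 3-OBn on bottom)
Conditions: TMSOTf (0.2 equiv), 14 : 15 about 1 : 1.1, CH2Cl2, −78 to −40 °C; Et3N quench
Reagents that add atoms: none
Why: Lewis-acid ionisation of the C4 ether and Friedel–Crafts attack by C8 of the upper unit of 14 (its most nucleophilic free position) form the 4→8 bond, the nucleophile entering anti to the 3-OH of the 2,3-cis electrophile so that C4 of the top unit is set 4β (3,4-trans).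

**Step 11**
Reactants: 16 deca-O-benzyl epiafzelechin-(4β→8)-ent-epiafzelechin-(4α→8)-epiafzelechin
Product: 17 epiafzelechin-(4β→8)-ent-epiafzelechin-(4α→8)-epiafzelechin (CNP0191553.2)
Conditions: H2 (1 atm), Pd(OH)2/C, THF/MeOH/H2O, rt
Reagents that add atoms: none
Why: Catalytic hydrogenolysis should cleave all ten benzyl ethers (nine aryl, one alkyl) without touching the interflavan bonds or any stereocenter.

**Compound list**
1 | (−)-epiafzelechin, (2R,3R)-2-(4-hydroxyphenyl)chromane-3,5,7-triol | Oc1ccc(cc1)[C@H]1Oc2cc(O)cc(O)c2C[C@H]1O | starting material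
2 | (2R,3R)-5,7-bis(benzyloxy)-2-[4-(benzyloxy)phenyl]chroman-3-ol | C(c1ccccc1)Oc1ccc(cc1)[C@H]1Oc2cc(OCc3ccccc3)cc(OCc3ccccc3)c2C[C@H]1O | intermediate
3 | (2R,3R)-3,5,7-tris(benzyloxy)-2-[4-(benzyloxy)phenyl]chromane | C(c1ccccc1)Oc1ccc(cc1)[C@H]1Oc2cc(OCc3ccccc3)cc(OCc3ccccc3)c2C[C@H]1OCc1ccccc1 | intermediate
4 | (2R,3R)-8-bromo-3,5,7-tris(benzyloxy)-2-[4-(benzyloxy)phenyl]chromane | C(c1ccccc1)Oc1ccc(cc1)[C@H]1Oc2c(Br)c(OCc3ccccc3)cc(OCc3ccccc3)c2C[C@H]1OCc1ccccc1 | intermediate
5 | 2,4,6-trihydroxybenzaldehyde | O=Cc1c(O)cc(O)cc1O | starting material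
6 | 2,4-bis(benzyloxy)-6-hydroxybenzaldehyde | O=Cc1c(O)cc(OCc2ccccc2)cc1OCc1ccccc1 | intermediate
7 | 8-lithio-3,5,7,4'-tetra-O-benzylepiafzelechin | C(c1ccccc1)Oc1ccc(cc1)[C@H]1Oc2c([Li])c(OCc3ccccc3)cc(OCc3ccccc3)c2C[C@H]1OCc1ccccc1 | intermediate
8 | sodium 3,5-bis(benzyloxy)-2-formylphenolate | [Na+].[O-]c1cc(OCc2ccccc2)cc(OCc2ccccc2)c1C=O | intermediate
9 | [4,6-bis(benzyloxy)-2-hydroxyphenyl]{(2R,3R)-3,5,7-tris(benzyloxy)-2-[4-(benzyloxy)phenyl]chroman-8-yl}methanol, both carbinol epimers | C(c1ccccc1)Oc1ccc(cc1)[C@H]1Oc2c(C(O)c3c(O)cc(OCc4ccccc4)cc3OCc3ccccc3)c(OCc3ccccc3)cc(OCc3ccccc3)c2C[C@H]1OCc1ccccc1 | intermediate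
10 | 1-(benzyloxy)-4-ethynylbenzene | C#Cc1ccc(OCc2ccccc2)cc1 | starting material
11 | (Z)-2-{2-[4-(benzyloxy)phenyl]ethenyl}-4,4,5,5-tetramethyl-1,3,2-dioxaborolane | CC1(C)OB(/C=C\c2ccc(OCc3ccccc3)cc2)OC1(C)C | intermediate
12 | o-quinone methide: 3,5-bis(benzyloxy)-6-({(2R,3R)-3,5,7-tris(benzyloxy)-2-[4-(benzyloxy)phenyl]chroman-8-yl}methylidene)cyclohexa-2,4-dien-1-one | C(c1ccccc1)Oc1ccc(cc1)[C@H]1Oc2c(C=C3C(=O)C=C(OCc4ccccc4)C=C3OCc3ccccc3)c(OCc3ccccc3)cc(OCc3ccccc3)c2C[C@H]1OCc1ccccc1 | intermediate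
13 | hepta-O-benzyl 3-deoxy-3-(pinacolboryl)-ent-epiafzelechin-(4α→8)-epiafzelechin (2-aryl and 3-boryl cis, 4-aryl trans to both) | c1c(OCc2ccccc2)cc(OCc2ccccc2)c2c1O[C@@H](c1ccc(OCc3ccccc3)cc1)[C@@H](B1OC(C)(C)C(C)(C)O1)[C@@H]2c1c(OCc2ccccc2)cc(OCc2ccccc2)c2c1O[C@H](c1ccc(OCc3ccccc3)cc1)[C@H](OCc1ccccc1)C2 | intermediate
14 | 5,7,4'-tri-O-benzyl-ent-epiafzelechin-(4α→8)-3,5,7,4'-tetra-O-benzylepiafzelechin, upper unit (2S,3S,4S), lower unit (2R,3R) | c1c(OCc2ccccc2)cc(OCc2ccccc2)c2c1O[C@@H](c1ccc(OCc3ccccc3)cc1)[C@@H](O)[C@@H]2c1c(OCc2ccccc2)cc(OCc2ccccc2)c2c1O[C@H](c1ccc(OCc3ccccc3)cc1)[C@H](OCc1ccccc1)C2 | intermediate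
15 | (2R,3R,4S)-5,7-bis(benzyloxy)-2-[4-(benzyloxy)phenyl]-4-(2-ethoxyethoxy)chroman-3-ol | C(c1ccccc1)Oc1ccc([C@H]2Oc3cc(OCc4ccccc4)cc(OCc4ccccc4)c3[C@H](OCCOCC)[C@H]2O)cc1 | intermediate
16 | deca-O-benzyl epiafzelechin-(4β→8)-ent-epiafzelechin-(4α→8)-epiafzelechin | c5ccccc5COc1ccc([C@H]2Oc3cc(OCc5ccccc5)cc(OCc5ccccc5)c3[C@H](c3c(OCc5ccccc5)cc(OCc5ccccc5)c4c3O[C@@H](c3ccc(OCc5ccccc5)cc3)[C@@H](O)[C@@H]4c3c(OCc5ccccc5)cc(OCc5ccccc5)c4c3O[C@H](c3ccc(OCc5ccccc5)cc3)[C@H](OCc3ccccc3)C4)[C@H]2O)cc1 | intermediate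
17 | epiafzelechin-(4β→8)-ent-epiafzelechin-(4α→8)-epiafzelechin, top (2R,3R,4R), middle (2S,3S,4R), bottom (2R,3R) | Oc1ccc([C@H]2Oc3cc(O)cc(O)c3[C@H](c3c(O)cc(O)c4c3O[C@@H](c3ccc(O)cc3)[C@@H](O)[C@@H]4c3c(O)cc(O)c4c3O[C@H](c3ccc(O)cc3)[C@H](O)C4)[C@H]2O)cc1 | target

**Step count**
Total step count: 11. Longest linear sequence: 8 steps (steps 1, 2, 3, 5, 7, 8, 10, 11).

**Steps most likely to fail**

Step 7. The donor-stabilised quinone methide may react too slowly with the boron-deactivated alkene. Friedel–Crafts self-condensation, loss of boron by a Petasis-type alkenyl transfer, erosion of the cis relationship through a long-lived benzylic cation, or poor facial discrimination by the catalyst could then take over. The fallback uses known chemistry only, sets out from 3 and comes back at 14. Commercial (+)-afzelechin (Oc1ccc(cc1)[C@H]1Oc2cc(O)cc(O)c2C[C@@H]1O) is epimerised at C2 in hot aqueous buffer (pH 9–10, 100 °C), through the ring-opened B-ring quinone methide, to ent-epiafzelechin F1, which is separated while recovered afzelechin is recycled. F1 is benzylated on its three phenols (BnBr, K2CO3, DMF) to 5,7,4'-tri-O-benzyl-ent-epiafzelechin F2. F2 is oxidised at C4 (DDQ, 2-ethoxyethanol, CH2Cl2) to the (2S,3S,4R)-4-(2-ethoxyethoxy) electrophile F3. F3 is condensed with an excess of 3 (TMSOTf, CH2Cl2, −78 °C), C8 of 3 attacking anti to the 3-OH, which should give 14 directly.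

Step 5. The hindered, di-ortho-substituted aryllithium may be protonated or add sluggishly to the phenoxide-deactivated, di-ortho-substituted aldehyde, and the very electron-rich benzhydrol may ionise during isolation. The fallback sets out from 4 and comes back at 9. The aryllithium 7 is made as before and quenched with DMF, a small electrophile, to give 8-formyl-3,5,7,4'-tetra-O-benzylepiafzelechin F4. F4 is then combined with the bromomagnesium phenolate of commercial 3,5-bis(benzyloxy)phenol (Oc1cc(OCc2ccccc2)cc(OCc2ccccc2)c1; EtMgBr, CH2Cl2, rt). This ortho-specific phenolate hydroxyalkylation runs through a six-membered magnesium chelate and should deliver the carbinol at the position between the phenol oxygen and a benzyloxy group, which is 9.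

Step 10. The electrophile 15 carries free C6/C8 positions of its own and may self-condense, and attack through C6 of either unit of 14 or over-oligomerisation may compete. The fallback sets out from 2 and comes back at 17. Compound 2 is brominated at C8 (NBS, CH2Cl2, −78 °C) to 8-bromo-5,7,4'-tri-O-benzylepiafzelechin F5. F5 is oxidised (DDQ, 2-ethoxyethanol) to the C8-blocked 8-bromo-4-(2-ethoxyethoxy) electrophile F6, which cannot self-condense through C8. F6 is coupled with 14 (TMSOTf, CH2Cl2, −78 °C) to the 8-bromo deca-O-benzyl trimer F7. Hydrogenolysis of F7 (H2, Pd(OH)2/C, Et3N, THF/MeOH/H2O) removes the bromine together with the ten benzyl groups and gives 17.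

Further compounds
F1 | step 7 | ent-epiafzelechin, (2S,3S)-2-(4-hydroxyphenyl)chromane-3,5,7-triol | Oc1ccc(cc1)[C@@H]1Oc2cc(O)cc(O)c2C[C@@H]1O
F2 | step 7 | (2S,3S)-5,7-bis(benzyloxy)-2-[4-(benzyloxy)phenyl]chroman-3-ol | C(c1ccccc1)Oc1ccc(cc1)[C@@H]1Oc2cc(OCc3ccccc3)cc(OCc3ccccc3)c2C[C@@H]1O
F3 | step 7 | (2S,3S,4R)-5,7-bis(benzyloxy)-2-[4-(benzyloxy)phenyl]-4-(2-ethoxyethoxy)chroman-3-ol | C(c1ccccc1)Oc1ccc([C@@H]2Oc3cc(OCc4ccccc4)cc(OCc4ccccc4)c3[C@@H](OCCOCC)[C@@H]2O)cc1
F4 | step 5 | (2R,3R)-3,5,7-tris(benzyloxy)-2-[4-(benzyloxy)phenyl]chromane-8-carbaldehyde | C(c1ccccc1)Oc1ccc(cc1)[C@H]1Oc2c(C=O)c(OCc3ccccc3)cc(OCc3ccccc3)c2C[C@H]1OCc1ccccc1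
F5 | step 10 | (2R,3R)-8-bromo-5,7-bis(benzyloxy)-2-[4-(benzyloxy)phenyl]chroman-3-ol | C(c1ccccc1)Oc1ccc(cc1)[C@H]1Oc2c(Br)c(OCc3ccccc3)cc(OCc3ccccc3)c2C[C@H]1O
F6 | step 10 | (2R,3R,4S)-8-bromo-5,7-bis(benzyloxy)-2-[4-(benzyloxy)phenyl]-4-(2-ethoxyethoxy)chroman-3-ol | C(c1ccccc1)Oc1ccc([C@H]2Oc3c(Br)c(OCc4ccccc4)cc(OCc4ccccc4)c3[C@H](OCCOCC)[C@H]2O)cc1
F7 | step 10 | 8-bromo (top unit) deca-O-benzyl epiafzelechin-(4β→8)-ent-epiafzelechin-(4α→8)-epiafzelechin | c5ccccc5COc1ccc([C@H]2Oc3c(Br)c(OCc5ccccc5)cc(OCc5ccccc5)c3[C@H](c3c(OCc5ccccc5)cc(OCc5ccccc5)c4c3O[C@@H](c3ccc(OCc5ccccc5)cc3)[C@@H](O)[C@@H]4c3c(OCc5ccccc5)cc(OCc5ccccc5)c4c3O[C@H](c3ccc(OCc5ccccc5)cc3)[C@H](OCc3ccccc3)C4)[C@H]2O)cc1
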